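Ring B (the quinone ring C1–C4/C4a/C8a) is disconnected at C4–C4a and C1–C2 into two ambiphiles: benzamide 3 (ring A; nucleophilic at C4a once lithiated, electrophilic at the C1 amide carbon) and the (R)-configured (Z)-β-iodoenal 10 (electrophilic C4 aldehyde, latent C2 vinyl anion). The key step exploits two features: C4a is the only ring A carbon flanked by both the C5 oxygen and the C8a carboxamide (cooperative ortho-lithiation), and C1 and C4 are carbonyl carbons joined by a cis C2=C3 unit. One pot (lithiation, aldehyde addition, iodine–lithium exchange, acylation, air oxidation) delivers the complete side-chain-bearing quinone 14; deprotection and Steglich esterification finish.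

Key step: step 8

Assumption: in the zinc–ProPhenol alkynylation the (S,S)-ligand is taken to direct the alkynyl group to the Si face of the aliphatic aldehyde, giving (R)-7; if the opposite sense applies, the (R,R)-ligand is used with no other change.

Step 1
Reactants: 1 methyl 2,5-dihydroxybenzoate
Product: 2 methyl 2,5-bis(methoxymethoxy)benzoate
Conditions: NaH, MOMCl, DMF, 0 °C → rt
Reagents that add atoms: chloromethyl methyl ether, COCCl
Why: Williamson-type O-alkylation of both sodium phenoxides installs the MOM acetals, which later serve as ortho-directing groups and as acid-labile phenol protection.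

Step 2
Reactants: 2 methyl 2,5-bis(methoxymethoxy)benzoate
Product: 3 N,N-diethyl-2,5-bis(methoxymethoxy)benzamide
Conditions: Et2NH, i-PrMgCl, THF, 0 °C → rt
Reagents that add atoms: diethylamine, CCNCC
Why: Bodroux aminolysis: the chloromagnesium amide formed in the flask should convert the methyl ester into the tertiary amide without touching the MOM acetals.

Step 3
Reactants: 4 4-methylpent-3-en-1-ol
Product: 5 4-methylpent-3-enal
Conditions: Dess–Martin periodinane, pyridine, CH2Cl2, 0 °C; used at once as a solution
Reagents that add atoms: none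
Why: Dess–Martin oxidation under buffered, non-basic conditions should give the β,γ-unsaturated aldehyde without migration of the double bond into conjugation.

Step 4
Reactants: 5 4-methylpent-3-enal; 6 methyl propiolate
Product: 7 methyl (4R)-4-hydroxy-7-methyloct-6-en-2-ynoate
Conditions: Me2Zn, (S,S)-ProPhenol (20 mol %), Ph3PO (40 mol %), toluene, 0–4 °C; aq NH4Cl
Reagents that add atoms: none
Why: Zinc–ProPhenol asymmetric alkynylation: the chiral dinuclear zinc catalyst should deliver the zinc acetylide of 6 to the Si face of the aldehyde, setting the (R)-carbinol that becomes C1' of the target.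

Step 5
Reactants: 7 methyl (4R)-4-hydroxy-7-methyloct-6-en-2-ynoate
Product: 8 methyl (4R)-4-[(tert-butyldimethylsilyl)oxy]-7-methyloct-6-en-2-ynoate
Conditions: TBSOTf, 2,6-lutidine, CH2Cl2, −78 °C
Reagents that add atoms: tert-butyldimethylsilyl triflate, CC(C)(C)[Si](C)(C)OS(=O)(=O)C(F)(F)F
Why: Silylation with a non-nucleophilic base avoids conjugate addition to the ynoate and gives an ether that withstands organolithiums and blocks lactonisation after the next step.

Step 6
Reactants: 8 methyl (4R)-4-[(tert-butyldimethylsilyl)oxy]-7-methyloct-6-en-2-ynoate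
Product: 9 methyl (2Z,4R)-4-[(tert-butyldimethylsilyl)oxy]-3-iodo-7-methylocta-2,6-dienoate
Conditions: LiI, AcOH, MeCN, 70 °C
Reagents that add atoms: lithium iodide, [Li+].[I-]
Why: Hydroiodination of the 2-ynoate (conjugate addition of iodide, anti protonation) should give the (Z)-3-iodo-2-enoate, with iodine cis to the ester carbon as the later ring closure requires.

Step 7
Reactants: 9 methyl (2Z,4R)-4-[(tert-butyldimethylsilyl)oxy]-3-iodo-7-methylocta-2,6-dienoate
Product: 10 (2Z,4R)-4-[(tert-butyldimethylsilyl)oxy]-3-iodo-7-methylocta-2,6-dienal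
Conditions: i-Bu2AlH (1.05 equiv), CH2Cl2, −78 °C; Rochelle salt work-up; used directly
Reagents that add atoms: none
Why: Partial ester reduction: the aluminium hemiacetal is stable at −78 °C and should release the aldehyde only on work-up, leaving the Z geometry, the vinyl iodide and the silyl ether untouched.

Step 8
Reactants: 3 N,N-diethyl-2,5-bis(methoxymethoxy)benzamide; 10 (2Z,4R)-4-[(tert-butyldimethylsilyl)oxy]-3-iodo-7-methylocta-2,6-dienal
Product: 14 2-[(1R)-1-[(tert-butyldimethylsilyl)oxy]-4-methylpent-3-en-1-yl]-5,8-bis(methoxymethoxy)naphthalene-1,4-dione, via aryllithium 11 (not isolated), via lithium alkoxide 12 (not isolated), via hydroquinone 13 (not isolated)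
Conditions: 3 (1.1 equiv), s-BuLi (1.05 equiv), TMEDA, THF, −78 °C; 10, −78 °C; t-BuLi (2.1 equiv), −78 → 0 °C; AcOH; then air, EtOAc, rt
Reagents that add atoms: none
Why: s-BuLi/TMEDA removes the ring A proton between the carboxamide and the neighbouring OMOM group of 3 to give 11, which adds 1,2 to the aldehyde of 10 (C4–C4a bond, alkoxide 12); t-BuLi then exchanges the vinylic iodine with retention of the Z geometry, the C2 vinyllithium attacks the diethylamide carbon (C1–C2 bond), the expelled LiNEt2 tautomerises the 4-oxido-naphthalen-1(4H)-one to the dianion of 13, and air after the acidic quench oxidises 13 to quinone 14. The closest known reaction type is the one-pot tandem directed-metalation route from ortho-lithiated tertiary benzamides and aryl aldehydes to anthraquinones, here with the second carbanion made by iodine–lithium exchange (Parham-type cyclisation) instead of a second deprotonation. Ring B closes by a 6-exo-trig addition–elimination of the vinyllithium at the amide carbonyl. No new stereocenter survives, since the transient carbinol carbon becomes the C4 carbonyl, and the (R)-centre of 10 carries no acidic hydrogen and should pass through unchanged. The step needs site-selective lithiation, which the cooperative amide/OMOM pair secures, and exchange before any attack of t-BuLi on the amide, which the rate of iodine–lithium exchange at −78 °C secures. The Z geometry of 10 holds lithium cis to the carbinol carbon so that only the six-membered closure is possible, and quenching with AcOH before aeration keeps diethylamine protonated so that it cannot add to the quinone.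

Step 9
Reactants: 14 2-[(1R)-1-[(tert-butyldimethylsilyl)oxy]-4-methylpent-3-en-1-yl]-5,8-bis(methoxymethoxy)naphthalene-1,4-dione
Product: 15 shikonin, 5,8-dihydroxy-2-[(1R)-1-hydroxy-4-methylpent-3-en-1-yl]naphthalene-1,4-dione
Conditions: HCl (2 M aq)/THF 1:3, rt, dark, Ar
Reagents that add atoms: none
Why: Acid-catalysed hydrolysis of the two aryl MOM acetals and of the secondary silyl ether in a non-nucleophilic co-solvent should release the naphthazarin and the carbinol; no bond to the stereocenter is broken.

Step 10
Reactants: 15 shikonin; 16 3-hydroxy-3-methylbutanoic acid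
Product: 17 beta-HIVS, (1R)-1-(5,8-dihydroxy-1,4-dioxo-1,4-dihydronaphthalen-2-yl)-4-methylpent-3-en-1-yl 3-hydroxy-3-methylbutanoate
Conditions: DCC, DMAP (cat.), CH2Cl2, 0 °C → rt
Reagents that add atoms: none
Why: Steglich esterification: the peri hydroxyls are locked in hydrogen bonds to the quinone carbonyls and the tertiary hydroxyl of 16 is too hindered, so the activated acid should acylate only the secondary side-chain alcohol, with retention at C1'.

Compound list
1 | methyl 2,5-dihydroxybenzoate | COC(=O)c1cc(O)ccc1O | starting material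
2 | methyl 2,5-bis(methoxymethoxy)benzoate | COC(=O)c1cc(OCOC)ccc1OCOC | intermediate
3 | N,N-diethyl-2,5-bis(methoxymethoxy)benzamide | CCN(CC)C(=O)c1cc(OCOC)ccc1OCOC | intermediate
4 | 4-methylpent-3-en-1-ol | CC(C)=CCCO | starting material
5 | 4-methylpent-3-enal | CC(C)=CCC=O | intermediate
6 | methyl propiolate | C#CC(=O)OC | starting material
7 | methyl (4R)-4-hydroxy-7-methyloct-6-en-2-ynoate | CC(C)=CC[C@@H](O)C#CC(=O)OC | intermediate
8 | methyl (4R)-4-[(tert-butyldimethylsilyl)oxy]-7-methyloct-6-en-2-ynoate | CC(C)=CC[C@@H](O[Si](C)(C)C(C)(C)C)C#CC(=O)OC | intermediate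
9 | methyl (2Z,4R)-4-[(tert-butyldimethylsilyl)oxy]-3-iodo-7-methylocta-2,6-dienoate | CC(C)=CC[C@@H](O[Si](C)(C)C(C)(C)C)/C(I)=C/C(=O)OC | intermediate
10 | (2Z,4R)-4-[(tert-butyldimethylsilyl)oxy]-3-iodo-7-methylocta-2,6-dienal | CC(C)=CC[C@@H](O[Si](C)(C)C(C)(C)C)/C(I)=C/C=O | intermediate
11 | [2-(diethylcarbamoyl)-3,6-bis(methoxymethoxy)phenyl]lithium | CCN(CC)C(=O)c1c([Li])c(OCOC)ccc1OCOC | intermediate
12 | lithium alkoxide of N,N-diethyl-2-[(2Z,4R)-4-[(tert-butyldimethylsilyl)oxy]-1-hydroxy-3-iodo-7-methylocta-2,6-dien-1-yl]-3,6-bis(methoxymethoxy)benzamide (both C1 epimers) | CC(C)=CC[C@@H](O[Si](C)(C)C(C)(C)C)/C(I)=C/C(O[Li])c1c(OCOC)ccc(OCOC)c1C(=O)N(CC)CC | intermediate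
13 | 2-[(1R)-1-[(tert-butyldimethylsilyl)oxy]-4-methylpent-3-en-1-yl]-5,8-bis(methoxymethoxy)naphthalene-1,4-diol | CC(C)=CC[C@@H](O[Si](C)(C)C(C)(C)C)c1cc(O)c2c(OCOC)ccc(OCOC)c2c1O | intermediate
14 | 2-[(1R)-1-[(tert-butyldimethylsilyl)oxy]-4-methylpent-3-en-1-yl]-5,8-bis(methoxymethoxy)naphthalene-1,4-dione | CC(C)=CC[C@@H](O[Si](C)(C)C(C)(C)C)C1=CC(=O)c2c(OCOC)ccc(OCOC)c2C1=O | intermediate
15 | shikonin, 5,8-dihydroxy-2-[(1R)-1-hydroxy-4-methylpent-3-en-1-yl]naphthalene-1,4-dione | CC(C)=CC[C@@H](O)C1=CC(=O)c2c(O)ccc(O)c2C1=O | intermediate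
16 | 3-hydroxy-3-methylbutanoic acid | CC(C)(O)CC(=O)O | starting material
17 | beta-HIVS, (1R)-1-(5,8-dihydroxy-1,4-dioxo-1,4-dihydronaphthalen-2-yl)-4-methylpent-3-en-1-yl 3-hydroxy-3-methylbutanoate | CC(C)=CC[C@@H](OC(=O)CC(C)(C)O)C1=CC(=O)c2c(O)ccc(O)c2C1=O | target

Total step count: 10. Longest linear sequence: 8 steps (steps 3 to 10, from 4 to 17).

Steps most likely to fail

Step 8. What may go wrong: loss of silanolate from the C2 vinyllithium (β-elimination to an allene), attack of t-BuLi on the amide, or incomplete in-between lithiation, so that ring B does not close. Fallback, from 3 and 10 back to 14: adduct 12 is generated as in step 8 but, in place of t-BuLi, is warmed to rt and quenched with AcOH, so that the alkoxide displaces diethylamide and gives the iodovinyl phthalide F1. i-Bu2AlH at −78 °C reduces the lactone to the lactol F2. CrCl2 with catalytic NiCl2 in DMF (intramolecular Nozaki–Hiyama–Kishi reaction on the open hydroxy-aldehyde form) then forms the C1–C2 bond without any organolithium and gives the 1,4-dihydronaphthalene-1,4-diol F3. MnO2 in CH2Cl2 oxidises F3 to quinone 14.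

Step 4. What may go wrong: enolisation of the aldehyde with double-bond migration or self-aldol, and eroded facial selectivity with an unbranched aldehyde. Fallback, from 5 and 6 back to 7: the lithium acetylide of 6 (LiN(SiMe3)2, THF, −78 °C) adds to 5 to give the racemic alcohol F4. Dess–Martin oxidation gives the ynone F5. (R)-Alpine-Borane, neat at rt (Midland reduction, alkynyl as the small group, no base present), reduces F5 to (R)-7.

Step 9. What may go wrong: acid-promoted ionisation at C1' of the freed naphthazarin (solvolysis, loss of configurational integrity), cyclisation of the liberated hydroxyl onto the prenyl double bond, or hydration of that double bond. Fallback, from 14 to target 17: HF·pyridine in THF/pyridine removes only the silyl ether to give the bis-MOM alcohol F6. Steglich esterification with 16 (DCC, DMAP) gives the bis-MOM ester F7. MgBr2·OEt2 in Et2O/CH2Cl2 at rt (chelation to the peri quinone carbonyls, non-protic acetal cleavage) removes both MOM groups and gives 17 directly.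

Further compounds
F1 | step 8 | 3-[(1Z,3R)-3-[(tert-butyldimethylsilyl)oxy]-2-iodo-6-methylhepta-1,5-dien-1-yl]-4,7-bis(methoxymethoxy)-2-benzofuran-1(3H)-one | CC(C)=CC[C@@H](O[Si](C)(C)C(C)(C)C)/C(I)=C/C1OC(=O)c2c(OCOC)ccc(OCOC)c21
F2 | step 8 | 3-[(1Z,3R)-3-[(tert-butyldimethylsilyl)oxy]-2-iodo-6-methylhepta-1,5-dien-1-yl]-4,7-bis(methoxymethoxy)-1,3-dihydro-2-benzofuran-1-ol | CC(C)=CC[C@@H](O[Si](C)(C)C(C)(C)C)/C(I)=C/C1OC(O)c2c(OCOC)ccc(OCOC)c21
F3 | step 8 | 2-[(1R)-1-[(tert-butyldimethylsilyl)oxy]-4-methylpent-3-en-1-yl]-5,8-bis(methoxymethoxy)-1,4-dihydronaphthalene-1,4-diol | CC(C)=CC[C@@H](O[Si](C)(C)C(C)(C)C)C1=CC(O)c2c(OCOC)ccc(OCOC)c2C1O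
F4 | step 4 | methyl 4-hydroxy-7-methyloct-6-en-2-ynoate (racemic) | CC(C)=CCC(O)C#CC(=O)OC
F5 | step 4 | methyl 7-methyl-4-oxooct-6-en-2-ynoate | CC(C)=CCC(=O)C#CC(=O)OC
F6 | step 9 | 2-[(1R)-1-hydroxy-4-methylpent-3-en-1-yl]-5,8-bis(methoxymethoxy)naphthalene-1,4-dione | CC(C)=CC[C@@H](O)C1=CC(=O)c2c(OCOC)ccc(OCOC)c2C1=O
F7 | step 9 | (1R)-1-[5,8-bis(methoxymethoxy)-1,4-dioxo-1,4-dihydronaphthalen-2-yl]-4-methylpent-3-en-1-yl 3-hydroxy-3-methylbutanoate | CC(C)=CC[C@@H](OC(=O)CC(C)(C)O)C1=CC(=O)c2c(OCOC)ccc(OCOC)c2C1=O
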